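The easy step is the loss of starting material: in the south run it stands at 34.8% after 12.0 h, which, read as a first-order fall, gives 0.0880 h⁻¹, a reading with its scatter.

- south: starting material 0.20 M; first nucleophile 0.50 M; second nucleophile 0.12 M; run made earlier
- flask: starting material 0.20 M; first nucleophile 0.500 M; second nucleophile 0.240 M; time 10 d

south run (percent of the starting material charged)

| time / h | target / % | starting material / % |
|---|---|---|
| 1.50 | 6.3 | 88.0 |
| 5.00 | 17.1 | 65.5 |
| 8.00 | 23.9 | 50.4 |
| 12.0 | 26.4 | 34.8 |
| 20.0 | 26.7 | 17.0 |
| 25.0 | 24.4 | 11.6 |

(readings scatter by 0.5 percentage points)

- time up to 10 d at which target stands highest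
- the amount of target, in percent of the starting material charged, at that time
- the first time at which target reaches 5.9%, in the same percent, in d

- a reading or a percentage of target counts all its forms, free or not

Now we follow one molecule. We assume that on leaving the starting material it reaches a fork, where first nucleophile takes it to target and second nucleophile takes it elsewhere, each in proportion to its concentration. At the first south reading, 6.3% of target stands against 12.0% of starting material lost, so the target share is 52.5%, a reading with its scatter. Dividing out the south charges gives the fork ratio 0.265, the rate of capture by first nucleophile over that by second at equal concentrations, which is a selectivity factor.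

The first setting to turn is second nucleophile. Going from 0.12 M to 0.240 M, twice the south charge, lowers the share to 35.6%. If the peak scales with the share, the highest south reading of 26.7% becomes 18.1% in the flask. Neglecting early loss of target, the share and the first-order fall put 5.9% of target in the flask at 0.0858 d.

The second setting is time. Target in the south run already falls from 26.7% at 20.0 h to 24.4% at 25.0 h, so we expect no gain in the flask from the longer 10 d, and a peak there near 0.667 d, between the two highest south readings.

The forecast differs, giving 38% at 1.1 d and the level at 0.055 d, on the view that second “nucleophile seems to protect or feed target”.

The flask gives 19.6% at 0.643 d and reaches the level at 0.0849 d.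

starting material → intermediate (k = 2.42 × 10⁻⁵ s⁻¹); first nucleophile + intermediate → target (k = 0.00129 L mol⁻¹ s⁻¹); second nucleophile + intermediate → other capture product (k = 0.00376 L mol⁻¹ s⁻¹); first nucleophile → decomposition product (k = 1.54 × 10⁻⁸ s⁻¹); crystals ⇌ target, rate k5*(cs5 - [target]) while solid is left; crystals form when [target] > cs5 (solubility = 0.130 M, k = 0.00111 s⁻¹); target ⇌ isomer of the product (K = 4.69, k = 1.85 × 10⁻⁵ s⁻¹) Starting from the south run, changing only second nucleophile moves the peak from 27.6% to 19.6%, while changing only the time leaves it at 27.6%. For a neighbour flask with 0.096 M of second nucleophile, the fork ratio gives a share of 58.0% and a peak of 29.5%, and that flask gives 29.9%.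

The earlier runs and the new flask were computed with constants of no real substance; noise was put on by code.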